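**Retrosynthetic overview**

1. Numbering (germacrane): C1 ring ketone, C4/C5 oxirane (C15 methyl on C4), C6 lactone carbinol, C7=C11 butenolide alkene, C8 and C10 acetoxy carbons, C12 lactone carbonyl, C13 hydroxymethyl. Target 29 comes from the silyl-protected tricycle 26 by protecting-group exchange (steps 18–20).
2. 26 comes from the acyclic epoxy aldehyde 23 by cutting C6–C7: one Ni/Cr-mediated alkenyl iodide–aldehyde coupling folds the chain into the ten-membered carbocycle, the alkoxide closes the butenolide in the same flask, and C6 is set.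
3. Enabling feature: the C6–C7 bond is shared by the ten-membered ring and the five-membered lactone, and C7 is the β-carbon of the C11=C7 enoate with C12 cis to C6. A (Z)-β-iodo enoate at C7 plus an aldehyde at C6 (next to the C4–C5 oxirane) therefore gives a cis-γ-oxido enoate that can only lactonize to the 6,12-olide.
4. 23 comes from ynoate 17 (iodide and formaldehyde across C7≡C11 install the iodine and C13; Sharpless epoxidation sets C4/C5), which comes from aldehyde 14 and methyl propiolate (C8 by catalyst control).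
5. 14 comes from lactone 5 (C10 from (R)-citramalic acid) and alkyllithium 12 (E-alkene by carboalumination). Ring order: oxirane (step 15), then carbocycle and butenolide together (step 17).

Key step: step 17

Assumption: the target is taken as drawn, (4R,5R,6S,8S,10R) in germacrane numbering with a trans oxirane, and the ProPhenol antipode in step 10 is the one that delivers the 8S carbinol (to be confirmed by Mosher ester analysis).

**Route**

Step 1
Reactants: 1 (R)-citramalic acid [(2R)-2-hydroxy-2-methylbutanedioic acid]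
Product: 2 2-[(4R)-2,2,4-trimethyl-5-oxo-1,3-dioxolan-4-yl]acetic acid
Conditions: 2,2-dimethoxypropane, TsOH·H2O (cat.), rt
Reagents that add atoms: 2,2-dimethoxypropane, COC(C)(C)OC
Why: Acid-catalysed transacetalization ties the α-hydroxy acid into the favoured five-membered dioxolanone and leaves the β-carboxyl free; the C10 stereocentre comes unchanged from the chiral pool.

Step 2
Reactants: 2 2-[(4R)-2,2,4-trimethyl-5-oxo-1,3-dioxolan-4-yl]acetic acid
Product: 4 (3R)-3-hydroxy-3-methyloxolan-2-one, via hydroxyethyl dioxolanone 3 (not isolated)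
Conditions: BH3·SMe2, THF, 0 °C to rt; MeOH quench; then TsOH (cat.), CH2Cl2, rt
Reagents that add atoms: none
Why: Chemoselective borane reduction of the free carboxylic acid, then acid-catalysed transacylation of the new primary alcohol onto the dioxolanone carbonyl (5-exo-trig, loss of acetone), should give the hydroxy lactone, as in the known malic acid to α-hydroxybutyrolactone sequence.

Step 3
Reactants: 4 (3R)-3-hydroxy-3-methyloxolan-2-one
Product: 5 (3R)-3-methyl-3-[(triethylsilyl)oxy]oxolan-2-one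
Conditions: TESOTf, 2,6-lutidine, CH2Cl2, −78 to 0 °C
Reagents that add atoms: triethylsilyl trifluoromethanesulfonate, CC[Si](CC)(CC)OS(=O)(=O)C(F)(F)F
Why: Silyl triflate silylation of the tertiary alcohol protects C10–O so that later organolithium addition is single and the β-oxy aldehyde of step 9 cannot eliminate or undergo retro-aldol cleavage.

Step 4
Reactants: 6 (but-3-yn-1-yloxy)(tert-butyl)dimethylsilane
Product: 8 (2E)-5-{[tert-butyl(dimethyl)silyl]oxy}-3-methylpent-2-en-1-ol, via alkenylalane 7 (not isolated)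
Conditions: Me3Al, Cp2ZrCl2, CH2Cl2, 0 °C to rt; then n-BuLi, THF, −78 °C; (CH2O)n, rt
Reagents that add atoms: trimethylaluminium, C[Al](C)C; formaldehyde (from paraformaldehyde), C=O
Why: Negishi zirconium-catalysed carboalumination adds methyl and aluminium syn across the terminal alkyne (methyl on the internal carbon), and hydroxymethylation of the alanate with retention fixes the E trisubstituted C4=C5 alkene.

Step 5
Reactants: 8 (2E)-5-{[tert-butyl(dimethyl)silyl]oxy}-3-methylpent-2-en-1-ol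
Product: 9 tert-butyl(dimethyl){[(3E)-3-methyl-5-(naphthalen-2-ylmethoxy)pent-3-en-1-yl]oxy}silane
Conditions: NaH, 2-(bromomethyl)naphthalene, Bu4NI (cat.), THF, 0 °C to rt
Reagents that add atoms: 2-(bromomethyl)naphthalene, BrCc1ccc2ccccc2c1
Why: Williamson etherification installs a 2-naphthylmethyl ether on C6–O that survives alkyllithium, MgI2 and silylation chemistry and is later removed oxidatively without touching silyl ethers.

Step 6
Reactants: 9 tert-butyl(dimethyl){[(3E)-3-methyl-5-(naphthalen-2-ylmethoxy)pent-3-en-1-yl]oxy}silane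
Product: 10 (3E)-3-methyl-5-(naphthalen-2-ylmethoxy)pent-3-en-1-ol
Conditions: TBAF, THF, 0 °C to rt
Reagents that add atoms: none
Why: Fluoride desilylation frees the primary homoallylic alcohol while the naphthylmethyl ether is inert.

Step 7
Reactants: 10 (3E)-3-methyl-5-(naphthalen-2-ylmethoxy)pent-3-en-1-ol
Product: 11 2-({[(2E)-5-iodo-3-methylpent-2-en-1-yl]oxy}methyl)naphthalene
Conditions: I2, PPh3, imidazole, CH2Cl2, 0 °C
Reagents that add atoms: iodine, [I][I]
Why: Appel-type iodination converts the primary alcohol into the iodide by SN2 displacement of the oxyphosphonium without touching the alkene geometry.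

Step 8
Reactants: 11 2-({[(2E)-5-iodo-3-methylpent-2-en-1-yl]oxy}methyl)naphthalene, 5 (3R)-3-methyl-3-[(triethylsilyl)oxy]oxolan-2-one
Product: 13 (3R,7E)-1-hydroxy-3,7-dimethyl-9-(naphthalen-2-ylmethoxy)-3-[(triethylsilyl)oxy]non-7-en-4-one, via alkyllithium 12 (not isolated)
Conditions: t-BuLi (2.1 equiv), Et2O, −78 °C; then 5, −78 °C; aq. NH4Cl
Reagents that add atoms: none
Why: Iodine–lithium exchange followed by single addition of the primary alkyllithium to the non-enolizable α-silyloxy lactone (the lithium lactolate is stable at −78 °C) forms the C1–C2 bond and gives the γ-hydroxy ketone.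

Step 9
Reactants: 13 (3R,7E)-1-hydroxy-3,7-dimethyl-9-(naphthalen-2-ylmethoxy)-3-[(triethylsilyl)oxy]non-7-en-4-one
Product: 14 (3R,7E)-3,7-dimethyl-9-(naphthalen-2-ylmethoxy)-4-oxo-3-[(triethylsilyl)oxy]non-7-enal
Conditions: Dess–Martin periodinane, NaHCO3, CH2Cl2, 0 °C to rt
Reagents that add atoms: none
Why: Dess–Martin oxidation of the primary alcohol (the open form of the hydroxy ketone) gives the C8 aldehyde under buffered, non-basic conditions.

Step 10
Reactants: 14 (3R,7E)-3,7-dimethyl-9-(naphthalen-2-ylmethoxy)-4-oxo-3-[(triethylsilyl)oxy]non-7-enal, 15 methyl propiolate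
Product: 16 methyl (4S,6R,10E)-4-hydroxy-6,10-dimethyl-12-(naphthalen-2-ylmethoxy)-7-oxo-6-[(triethylsilyl)oxy]dodec-10-en-2-ynoate
Conditions: ProPhenol ligand (antipode giving 8S, 10 mol %), Me2Zn, Ph3P=O (20 mol %), toluene, 4 °C
Reagents that add atoms: none
Why: Zinc–ProPhenol asymmetric alkynylation adds the zinc alkynylide of methyl propiolate to the aldehyde only (the α-quaternary ketone is inert), and the C8 stereocentre is set by the chiral dinuclear zinc catalyst.

Step 11
Reactants: 16 methyl (4S,6R,10E)-4-hydroxy-6,10-dimethyl-12-(naphthalen-2-ylmethoxy)-7-oxo-6-[(triethylsilyl)oxy]dodec-10-en-2-ynoate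
Product: 17 methyl (4S,6R,10E)-6,10-dimethyl-12-(naphthalen-2-ylmethoxy)-7-oxo-4,6-bis[(triethylsilyl)oxy]dodec-10-en-2-ynoate
Conditions: TESCl, imidazole, CH2Cl2, 0 °C
Reagents that add atoms: chlorotriethylsilane, CC[Si](Cl)(CC)CC
Why: Silylation of the secondary propargylic alcohol gives a C8 oxygen that cannot lactonize onto C12 and cannot act as a leaving group next to the later alkenylmetal.

Step 12
Reactants: 17 methyl (4S,6R,10E)-6,10-dimethyl-12-(naphthalen-2-ylmethoxy)-7-oxo-4,6-bis[(triethylsilyl)oxy]dodec-10-en-2-ynoate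
Product: 19 methyl (2Z,4S,6R,10E)-2-(hydroxymethyl)-3-iodo-6,10-dimethyl-12-(naphthalen-2-ylmethoxy)-7-oxo-4,6-bis[(triethylsilyl)oxy]dodeca-2,10-dienoate, via iodomagnesium allenolate 18 (not isolated)
Conditions: MgI2, CH2O (monomeric, from cracked paraformaldehyde), CH2Cl2, −40 to 0 °C
Reagents that add atoms: magnesium diiodide, [Mg+2].[I-].[I-]; formaldehyde, C=O
Why: Iodo-aldol (β-iodo Baylis–Hillman-type) three-component coupling: iodide adds to C7 of the magnesium-activated ynoate and the allenolate is hydroxymethylated at C11 anti to the iodide (kinetic trans-addition, as in the Z-selective couplings of propiolates), which places iodine cis to CO2Me and C13 cis to C8.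

Step 13
Reactants: 19 methyl (2Z,4S,6R,10E)-2-(hydroxymethyl)-3-iodo-6,10-dimethyl-12-(naphthalen-2-ylmethoxy)-7-oxo-4,6-bis[(triethylsilyl)oxy]dodeca-2,10-dienoate
Product: 20 methyl (2Z,4S,6R,10E)-2-({[tert-butyl(diphenyl)silyl]oxy}methyl)-3-iodo-6,10-dimethyl-12-(naphthalen-2-ylmethoxy)-7-oxo-4,6-bis[(triethylsilyl)oxy]dodeca-2,10-dienoate
Conditions: TBDPSCl, imidazole, CH2Cl2, 0 °C to rt
Reagents that add atoms: tert-butyl(chloro)diphenylsilane, CC(C)(C)[Si](Cl)(c1ccccc1)c1ccccc1
Why: Silylation of the primary C13 alcohol with a robust silyl group that outlasts the later selective removal of the two triethylsilyl ethers and the acetylation.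

Step 14
Reactants: 20 methyl (2Z,4S,6R,10E)-2-({[tert-butyl(diphenyl)silyl]oxy}methyl)-3-iodo-6,10-dimethyl-12-(naphthalen-2-ylmethoxy)-7-oxo-4,6-bis[(triethylsilyl)oxy]dodeca-2,10-dienoate
Product: 21 methyl (2Z,4S,6R,10E)-2-({[tert-butyl(diphenyl)silyl]oxy}methyl)-12-hydroxy-3-iodo-6,10-dimethyl-7-oxo-4,6-bis[(triethylsilyl)oxy]dodeca-2,10-dienoate
Conditions: DDQ, CH2Cl2/pH 7 buffer, 0 °C to rt
Reagents that add atoms: none
Why: Oxidative cleavage of the 2-naphthylmethyl ether (benzylic hydride abstraction by DDQ, then hydrolysis) frees the C6 allylic alcohol while silyl ethers, alkenyl iodide and ester are inert.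

Step 15
Reactants: 21 methyl (2Z,4S,6R,10E)-2-({[tert-butyl(diphenyl)silyl]oxy}methyl)-12-hydroxy-3-iodo-6,10-dimethyl-7-oxo-4,6-bis[(triethylsilyl)oxy]dodeca-2,10-dienoate
Product: 22 methyl (2Z,4S,6R)-2-({[tert-butyl(diphenyl)silyl]oxy}methyl)-9-[(2R,3R)-3-(hydroxymethyl)-2-methyloxiran-2-yl]-3-iodo-6-methyl-7-oxo-4,6-bis[(triethylsilyl)oxy]non-2-enoate
Conditions: Ti(OiPr)4 (cat.), D-(−)-diisopropyl tartrate, t-BuOOH, 4 Å MS, CH2Cl2, −20 °C
Reagents that add atoms: tert-butyl hydroperoxide, CC(C)(C)OO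
Why: Sharpless asymmetric epoxidation of the E allylic alcohol with the D-(−)-tartrate ligand sets C4 (R) and C5 (R) by reagent control (the enantiomeric series to the (2S,3S)-epoxide that the L-(+)-ester gives with geraniol-type alcohols); the electron-poor iodoenoate alkene is untouched.

Step 16
Reactants: 22 methyl (2Z,4S,6R)-2-({[tert-butyl(diphenyl)silyl]oxy}methyl)-9-[(2R,3R)-3-(hydroxymethyl)-2-methyloxiran-2-yl]-3-iodo-6-methyl-7-oxo-4,6-bis[(triethylsilyl)oxy]non-2-enoate
Product: 23 methyl (2Z,4S,6R)-2-({[tert-butyl(diphenyl)silyl]oxy}methyl)-9-[(2R,3S)-3-formyl-2-methyloxiran-2-yl]-3-iodo-6-methyl-7-oxo-4,6-bis[(triethylsilyl)oxy]non-2-enoate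
Conditions: Dess–Martin periodinane, NaHCO3, CH2Cl2, 0 °C; used directly
Reagents that add atoms: none
Why: Buffered Dess–Martin oxidation gives the α,β-epoxy aldehyde without epimerization or oxirane opening (the C5 descriptor changes only because of the priority rules).

Step 17
Reactants: 23 methyl (2Z,4S,6R)-2-({[tert-butyl(diphenyl)silyl]oxy}methyl)-9-[(2R,3S)-3-formyl-2-methyloxiran-2-yl]-3-iodo-6-methyl-7-oxo-4,6-bis[(triethylsilyl)oxy]non-2-enoate
Product: 26 (4R,5R,6S,8S,10R)-13-[(tert-butyldiphenylsilyl)oxy]-4,5-epoxy-1-oxo-8,10-bis[(triethylsilyl)oxy]germacr-7(11)-en-12,6-olide, via alkenylchromium dichloride 24 (not isolated), via hydroxy ester 25 (not isolated)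
Conditions: CrCl2 (8 equiv), NiCl2 (1 mol % of CrCl2), degassed DMSO, 2 mM (slow addition of 23), rt; aqueous work-up
Reagents that add atoms: none
Why: NiCl2 is reduced by CrCl2 to zerovalent nickel, which inserts into the C7–iodine bond with retention, transmetalation gives the trivalent alkenylchromium 24, this adds to the C6 aldehyde, and the chromium alkoxide 25 attacks the cis methyl ester at C12 and expels methoxide to give the butenolide. The closest known reaction types are Nozaki–Hiyama–Kishi macrocyclizations of alkenyl iodides onto aldehydes, the one-pot coupling–lactonization of (Z)-β-iodo enoates with aldehydes to butenolides, and chromium-mediated Barbier-type closures of ten-membered carbocycles onto α,β-epoxy aldehydes. The ten-membered carbocycle closes by 10-exo-trig addition to the aldehyde C=O and the butenolide by 5-exo-trig acyl substitution at C12. The only new stereocentre, C6, is controlled by the adjacent oxirane carbon C5: C7 attacks anti to the C5–O bond while the chromium-bound carbonyl oxygen is turned toward the oxirane oxygen and the ring periphery (s-trans to C4, to which C7 is tethered), which places H5 and H6 anti and should give 6S. The step needs chemoselectivity for the aldehyde over the C1 ketone (intrinsic to organochromium reagents), the Z iodoenoate geometry from step 12 so that only the 6,12-lactone can form, silyl rather than acyl protection at C8 and C10 so that neither β-elimination at C8 nor reductive loss of the α-keto oxygen at C10 occurs, and high dilution to favour ring closure over oligomerization.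

Step 18
Reactants: 26 (4R,5R,6S,8S,10R)-13-[(tert-butyldiphenylsilyl)oxy]-4,5-epoxy-1-oxo-8,10-bis[(triethylsilyl)oxy]germacr-7(11)-en-12,6-olide
Product: 27 (4R,5R,6S,8S,10R)-13-[(tert-butyldiphenylsilyl)oxy]-4,5-epoxy-8,10-dihydroxy-1-oxogermacr-7(11)-en-12,6-olide
Conditions: HF·pyridine, pyridine, THF, 0 °C
Reagents that add atoms: none
Why: Buffered fluoride desilylation removes the two triethylsilyl ethers, which are orders of magnitude more labile than the primary tert-butyldiphenylsilyl ether, and the 8-hydroxyl cannot translactonize because C12 is trans to C8.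

Step 19
Reactants: 27 (4R,5R,6S,8S,10R)-13-[(tert-butyldiphenylsilyl)oxy]-4,5-epoxy-8,10-dihydroxy-1-oxogermacr-7(11)-en-12,6-olide
Product: 28 (4R,5R,6S,8S,10R)-8,10-diacetoxy-13-[(tert-butyldiphenylsilyl)oxy]-4,5-epoxy-1-oxogermacr-7(11)-en-12,6-olide
Conditions: Ac2O, DMAP, Et3N, CH2Cl2, rt to 35 °C
Reagents that add atoms: acetic anhydride, CC(=O)OC(C)=O
Why: DMAP-catalysed acylation acetylates the secondary C8 and the tertiary α-keto C10 hydroxyls under weakly basic conditions that should not deprotonate the butenolide γ-position.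

Step 20
Reactants: 28 (4R,5R,6S,8S,10R)-8,10-diacetoxy-13-[(tert-butyldiphenylsilyl)oxy]-4,5-epoxy-1-oxogermacr-7(11)-en-12,6-olide
Product: 29 (4R,5R,6S,8S,10R)-8,10-diacetoxy-4,5-epoxy-13-hydroxy-1-oxogermacr-7(11)-en-12,6-olide (CNP0266633.2)
Conditions: TBAF, AcOH (1:1), THF, rt
Reagents that add atoms: none
Why: Acetic acid-buffered fluoride desilylation frees the primary C13 alcohol at near-neutral pH, which the acetates, the oxirane and the base-sensitive butenolide should tolerate.

**Compound list**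

1 | (R)-citramalic acid | C[C@@](O)(CC(=O)O)C(=O)O | starting material
2 | 2-[(4R)-2,2,4-trimethyl-5-oxo-1,3-dioxolan-4-yl]acetic acid | C[C@]1(CC(=O)O)OC(C)(C)OC1=O | intermediate
3 | (5R)-5-(2-hydroxyethyl)-2,2,5-trimethyl-1,3-dioxolan-4-one | C[C@]1(CCO)OC(C)(C)OC1=O | intermediate
4 | (3R)-3-hydroxy-3-methyloxolan-2-one | C[C@@]1(O)CCOC1=O | intermediate
5 | (3R)-3-methyl-3-[(triethylsilyl)oxy]oxolan-2-one | C[C@@]1(O[Si](CC)(CC)CC)CCOC1=O | intermediate
6 | (but-3-yn-1-yloxy)(tert-butyl)dimethylsilane | C#CCCO[Si](C)(C)C(C)(C)C | starting material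
7 | [(1E)-4-{[tert-butyl(dimethyl)silyl]oxy}-2-methylbut-1-en-1-yl]dimethylalane | C[Al](C)/C=C(\C)CCO[Si](C)(C)C(C)(C)C | intermediate
8 | (2E)-5-{[tert-butyl(dimethyl)silyl]oxy}-3-methylpent-2-en-1-ol | OC/C=C(\C)CCO[Si](C)(C)C(C)(C)C | intermediate
9 | tert-butyl(dimethyl){[(3E)-3-methyl-5-(naphthalen-2-ylmethoxy)pent-3-en-1-yl]oxy}silane | CC(C)(C)[Si](C)(C)OCC/C(C)=C/COCc1ccc2ccccc2c1 | intermediate
10 | (3E)-3-methyl-5-(naphthalen-2-ylmethoxy)pent-3-en-1-ol | OCC/C(C)=C/COCc1ccc2ccccc2c1 | intermediate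
11 | 2-({[(2E)-5-iodo-3-methylpent-2-en-1-yl]oxy}methyl)naphthalene | ICC/C(C)=C/COCc1ccc2ccccc2c1 | intermediate
12 | [(3E)-3-methyl-5-(naphthalen-2-ylmethoxy)pent-3-en-1-yl]lithium | [Li]CC/C(C)=C/COCc1ccc2ccccc2c1 | intermediate
13 | (3R,7E)-1-hydroxy-3,7-dimethyl-9-(naphthalen-2-ylmethoxy)-3-[(triethylsilyl)oxy]non-7-en-4-one | OCC[C@@](C)(O[Si](CC)(CC)CC)C(=O)CC/C(C)=C/COCc1ccc2ccccc2c1 | intermediate
14 | (3R,7E)-3,7-dimethyl-9-(naphthalen-2-ylmethoxy)-4-oxo-3-[(triethylsilyl)oxy]non-7-enal | O=CC[C@@](C)(O[Si](CC)(CC)CC)C(=O)CC/C(C)=C/COCc1ccc2ccccc2c1 | intermediate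
15 | methyl propiolate | C#CC(=O)OC | starting material
16 | methyl (4S,6R,10E)-4-hydroxy-6,10-dimethyl-12-(naphthalen-2-ylmethoxy)-7-oxo-6-[(triethylsilyl)oxy]dodec-10-en-2-ynoate | COC(=O)C#C[C@@H](O)C[C@@](C)(O[Si](CC)(CC)CC)C(=O)CC/C(C)=C/COCc1ccc2ccccc2c1 | intermediate
17 | methyl (4S,6R,10E)-6,10-dimethyl-12-(naphthalen-2-ylmethoxy)-7-oxo-4,6-bis[(triethylsilyl)oxy]dodec-10-en-2-ynoate | COC(=O)C#C[C@@H](O[Si](CC)(CC)CC)C[C@@](C)(O[Si](CC)(CC)CC)C(=O)CC/C(C)=C/COCc1ccc2ccccc2c1 | intermediate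
18 | iodomagnesium allenolate of 17 carrying iodine at C7 (methyl 3-iodo-2,3-dienoate enolate) | COC(O[Mg]I)=C=C(I)[C@@H](O[Si](CC)(CC)CC)C[C@@](C)(O[Si](CC)(CC)CC)C(=O)CC/C(C)=C/COCc1ccc2ccccc2c1 | intermediate
19 | methyl (2Z,4S,6R,10E)-2-(hydroxymethyl)-3-iodo-6,10-dimethyl-12-(naphthalen-2-ylmethoxy)-7-oxo-4,6-bis[(triethylsilyl)oxy]dodeca-2,10-dienoate | COC(=O)/C(CO)=C(\I)[C@@H](O[Si](CC)(CC)CC)C[C@@](C)(O[Si](CC)(CC)CC)C(=O)CC/C(C)=C/COCc1ccc2ccccc2c1 | intermediate
20 | methyl (2Z,4S,6R,10E)-2-({[tert-butyl(diphenyl)silyl]oxy}methyl)-3-iodo-6,10-dimethyl-12-(naphthalen-2-ylmethoxy)-7-oxo-4,6-bis[(triethylsilyl)oxy]dodeca-2,10-dienoate | COC(=O)/C(CO[Si](c1ccccc1)(c1ccccc1)C(C)(C)C)=C(\I)[C@@H](O[Si](CC)(CC)CC)C[C@@](C)(O[Si](CC)(CC)CC)C(=O)CC/C(C)=C/COCc1ccc2ccccc2c1 | intermediate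
21 | methyl (2Z,4S,6R,10E)-2-({[tert-butyl(diphenyl)silyl]oxy}methyl)-12-hydroxy-3-iodo-6,10-dimethyl-7-oxo-4,6-bis[(triethylsilyl)oxy]dodeca-2,10-dienoate | COC(=O)/C(CO[Si](c1ccccc1)(c1ccccc1)C(C)(C)C)=C(\I)[C@@H](O[Si](CC)(CC)CC)C[C@@](C)(O[Si](CC)(CC)CC)C(=O)CC/C(C)=C/CO | intermediate
22 | methyl (2Z,4S,6R)-2-({[tert-butyl(diphenyl)silyl]oxy}methyl)-9-[(2R,3R)-3-(hydroxymethyl)-2-methyloxiran-2-yl]-3-iodo-6-methyl-7-oxo-4,6-bis[(triethylsilyl)oxy]non-2-enoate | COC(=O)/C(CO[Si](c1ccccc1)(c1ccccc1)C(C)(C)C)=C(\I)[C@@H](O[Si](CC)(CC)CC)C[C@@](C)(O[Si](CC)(CC)CC)C(=O)CC[C@@]1(C)O[C@@H]1CO | intermediate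
23 | methyl (2Z,4S,6R)-2-({[tert-butyl(diphenyl)silyl]oxy}methyl)-9-[(2R,3S)-3-formyl-2-methyloxiran-2-yl]-3-iodo-6-methyl-7-oxo-4,6-bis[(triethylsilyl)oxy]non-2-enoate | COC(=O)/C(CO[Si](c1ccccc1)(c1ccccc1)C(C)(C)C)=C(\I)[C@@H](O[Si](CC)(CC)CC)C[C@@](C)(O[Si](CC)(CC)CC)C(=O)CC[C@@]1(C)O[C@@H]1C=O | intermediate
24 | C7 alkenylchromium dichloride derived from 23 (chromium in place of iodine, geometry retained) | COC(=O)/C(CO[Si](c1ccccc1)(c1ccccc1)C(C)(C)C)=C(\[Cr](Cl)Cl)[C@@H](O[Si](CC)(CC)CC)C[C@@](C)(O[Si](CC)(CC)CC)C(=O)CC[C@@]1(C)O[C@@H]1C=O | intermediate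
25 | ten-membered (6S)-hydroxy methyl ester (formed as its chromium alkoxide; C12 ester cis to C6) | CC[Si](CC)(CC)O[C@H]1C[C@@](C)(O[Si](CC)(CC)CC)C(=O)CC[C@@]2(C)O[C@@H]2[C@@H](O)/C1=C(/CO[Si](c1ccccc1)(c1ccccc1)C(C)(C)C)C(=O)OC | intermediate
26 | (4R,5R,6S,8S,10R)-13-[(tert-butyldiphenylsilyl)oxy]-4,5-epoxy-1-oxo-8,10-bis[(triethylsilyl)oxy]germacr-7(11)-en-12,6-olide | CC[Si](CC)(CC)O[C@H]1C[C@@](C)(O[Si](CC)(CC)CC)C(=O)CC[C@@]2(C)O[C@@H]2[C@H]2OC(=O)C(CO[Si](c3ccccc3)(c3ccccc3)C(C)(C)C)=C12 | intermediate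
27 | (4R,5R,6S,8S,10R)-13-[(tert-butyldiphenylsilyl)oxy]-4,5-epoxy-8,10-dihydroxy-1-oxogermacr-7(11)-en-12,6-olide | O[C@H]1C[C@@](C)(O)C(=O)CC[C@@]2(C)O[C@@H]2[C@H]2OC(=O)C(CO[Si](c3ccccc3)(c3ccccc3)C(C)(C)C)=C12 | intermediate
28 | (4R,5R,6S,8S,10R)-8,10-diacetoxy-13-[(tert-butyldiphenylsilyl)oxy]-4,5-epoxy-1-oxogermacr-7(11)-en-12,6-olide | CC(=O)O[C@H]1C[C@@](C)(OC(C)=O)C(=O)CC[C@@]2(C)O[C@@H]2[C@H]2OC(=O)C(CO[Si](c3ccccc3)(c3ccccc3)C(C)(C)C)=C12 | intermediate
29 | (4R,5R,6S,8S,10R)-8,10-diacetoxy-4,5-epoxy-13-hydroxy-1-oxogermacr-7(11)-en-12,6-olide (CNP0266633.2) | CC(=O)O[C@H]1C[C@@](C)(OC(C)=O)C(=O)CC[C@@]2(C)O[C@@H]2[C@H]2OC(=O)C(CO)=C12 | target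

**Summary**

Total step count: 20. Longest linear sequence: 17 steps (6 to 29: steps 4–7, then 8–20). The other branch (1 to 29) is 16 steps.

**Steps most likely to fail**

1. Step 17. What may go wrong: C7 may attack the other aldehyde face through the Felkin–Anh-type rotamer and give the C6 epimer, and a slow ten-membered closure may lose out to intermolecular coupling or simple reduction of the iodide. Fallback (sets out from 21, returns at 26): the oxirane is deferred so that C6 is set by a reagent and the oxirane by the ring. MnO2 (CH2Cl2, rt) should oxidize 21 to the enal F1. Ring closure of F1 with CrCl2/NiCl2 at high dilution in the presence of a chiral sulfonamide ligand for chromium (asymmetric Nozaki–Hiyama–Kishi conditions, ligand antipode chosen for the C6 configuration of the target) should give the hydroxy ester F2, which lactonizes in the flask to the dienolide F3. Epoxidation of F3 with mCPBA (NaHCO3, CH2Cl2, 0 °C) on the exposed outer face of the E-4,5-alkene, the face normally attacked in germacranolide 4,5-alkenes next to a 6,12-lactone, should then give 26.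

2. Step 12. What may go wrong: formaldehyde may enter on the iodine side of the allenolate and give the wrong alkene geometry (C13 cis to iodine), or the allenolate may simply be protonated. Fallback (sets out from 16, returns at 20): the free C8 hydroxyl is used as an internal delivery arm. Treating 16 with MgI2 and monomeric CH2O (CH2Cl2, −40 to 0 °C) lets the C8 magnesium alkoxide bind formaldehyde and deliver it to C11 on the C8 side, which is the required geometry, to give the diol F4. Any wrong isomer reveals itself by lactonizing (C12 onto the C8 oxygen) and is removed by chromatography. TBDPSCl/imidazole should silylate only the primary hydroxyl to give the silyl ether F5, and TESCl/imidazole then gives 20.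

3. Step 10. What may go wrong: facial discrimination at the aldehyde may be insufficient if catalyst and the C10 centre are mismatched, which would leave 16 mixed with its C8 epimer. Fallback (sets out from 16 as the epimer mixture, returns at 16): C8 is set by reduction instead of addition. Dess–Martin oxidation should give the ynone F6, and Midland reduction with (S)-Alpine-Borane (THF, rt), which reduces only the unhindered alkynyl ketone and leaves the α-quaternary C1 ketone alone, should return 16 as the 8S alcohol.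

Further compounds
F1 | step 17 | methyl (2Z,4S,6R,10E)-2-({[tert-butyl(diphenyl)silyl]oxy}methyl)-3-iodo-6,10-dimethyl-7,12-dioxo-4,6-bis[(triethylsilyl)oxy]dodeca-2,10-dienoate | COC(=O)/C(CO[Si](c1ccccc1)(c1ccccc1)C(C)(C)C)=C(\I)[C@@H](O[Si](CC)(CC)CC)C[C@@](C)(O[Si](CC)(CC)CC)C(=O)CC/C(C)=C/C=O
F2 | step 17 | ten-membered C6 hydroxy methyl ester with E-4,5-alkene (open form of F3; C12 ester cis to C6) | CC[Si](CC)(CC)O[C@H]1C[C@@](C)(O[Si](CC)(CC)CC)C(=O)CC/C(C)=C/[C@@H](O)/C1=C(/CO[Si](c1ccccc1)(c1ccccc1)C(C)(C)C)C(=O)OC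
F3 | step 17 | (4E,6R,8S,10R)-13-[(tert-butyldiphenylsilyl)oxy]-1-oxo-8,10-bis[(triethylsilyl)oxy]germacra-4,7(11)-dien-12,6-olide | CC[Si](CC)(CC)O[C@H]1C[C@@](C)(O[Si](CC)(CC)CC)C(=O)CC/C(C)=C/[C@H]2OC(=O)C(CO[Si](c3ccccc3)(c3ccccc3)C(C)(C)C)=C12
F4 | step 12 | methyl (2Z,4S,6R,10E)-4-hydroxy-2-(hydroxymethyl)-3-iodo-6,10-dimethyl-12-(naphthalen-2-ylmethoxy)-7-oxo-6-[(triethylsilyl)oxy]dodeca-2,10-dienoate | COC(=O)/C(CO)=C(\I)[C@@H](O)C[C@@](C)(O[Si](CC)(CC)CC)C(=O)CC/C(C)=C/COCc1ccc2ccccc2c1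
F5 | step 12 | methyl (2Z,4S,6R,10E)-2-({[tert-butyl(diphenyl)silyl]oxy}methyl)-4-hydroxy-3-iodo-6,10-dimethyl-12-(naphthalen-2-ylmethoxy)-7-oxo-6-[(triethylsilyl)oxy]dodeca-2,10-dienoate | COC(=O)/C(CO[Si](c1ccccc1)(c1ccccc1)C(C)(C)C)=C(\I)[C@@H](O)C[C@@](C)(O[Si](CC)(CC)CC)C(=O)CC/C(C)=C/COCc1ccc2ccccc2c1
F6 | step 10 | methyl (6R,10E)-6,10-dimethyl-12-(naphthalen-2-ylmethoxy)-4,7-dioxo-6-[(triethylsilyl)oxy]dodec-10-en-2-ynoate | COC(=O)C#CC(=O)C[C@@](C)(O[Si](CC)(CC)CC)C(=O)CC/C(C)=C/COCc1ccc2ccccc2c1
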